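All runs stem from a simulated flask from invented constants; noise was put on by code.

the same everywhere: starting material 48 mM
- west: catalyst 0.67 mM; temperature 20 °C; run made earlier
- south-east: catalyst 1.1 mM; temperature 32 °C; run made earlier
- zeta: catalyst 0.48 mM; at 25 °C until 12 h, from then on at 40 °C; time 40 h
- delta: catalyst 0.48 mM; temperature 40 °C; time 40 h
- eta: catalyst 0.48 mM; temperature 25 °C; time 40 h

- west (time / h: target / %, starting material / %): 15.0: 58.6, 29.8; 30.0: 64.4, 17.8; 60.0: 68.4, 14.1; 72.0: 66.8, 13.2; 120: 67.5, 12.8
- south-east (time / h: target / %, starting material / %): 6.00: 58.3, 33.9; 12.0: 57.4, 33.0; 20.0: 57.6, 33.2; 25.0: 57.6, 32.5; 30.0: 56.2, 33.2; 40.0: 59.2, 34.9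

(each reading ± 1 percentage point)

- the flask that comes out highest in amount of target, in percent of the starting material charged, or "all alike" when all lie within 1.5 percentage points (zeta / delta / eta / all alike)
- target at the end, in percent of the starting material charged, zeta
- target at the end, in percent of the starting material charged, delta
- target at the end, in percent of the starting material charged, eta

- the numbers in the tables scatter by 1 percentage point (one standard deviation)
- on the list of suspects stand: target + catalyst <-> isomer of the product A + catalyst; starting material + catalyst <-> target + catalyst; isomer of the product A + catalyst <-> isomer of the product B + catalyst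

1. 5.05 is the plateau ratio: [target]/[starting material] in a flask that has stopped moving, read here from the last 3 west readings at 20 °C. The 6 south-east readings at 32 °C give 1.73. This reckoning takes both plateaus as equilibria, which a catalyst reaches sooner but does not shift.

2. Fastest rung: south-east stands flat within the scatter from its first reading at 6.00 h, which this reckoning counts as about 5 half-lives or more, so its half-life is about 1.20 h or less. This reckoning takes the catalyst as constant, so each step is pseudo-first-order, with speed in proportion to [catalyst]. At 0.48 mM and 32 °C that becomes 2.75 h.

3. Next rung: west's excess of starting material over its plateau gives a half-life of 6.36 h at 20 °C, or 8.88 h at 0.48 mM, longer than the 32 °C figure.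

4. Slowest rung: zeta spends 28.0 h at 40 °C, about 10.2 half-lives of the 32 °C figure, and 40 °C is the hotter of the two. Eta's 40 h at 25 °C hold 4.50 even of the 20 °C half-lives. So zeta should forget its 25 °C stage and end like delta.

5. Taking ln(ratio) as straight in temperature gives 3.23 at 25 °C and 0.843 at 40 °C. Isomers per target, read as what is missing from the two columns, 0.282 in west and 0.153 in south-east, are carried over in temperature in the same manner. Target is then 1/(1 + 1/ratio + isomers per target): 65.4% for eta, and 43.7% for both zeta and delta.

6. The forecast differs: eta highest, with 50% in zeta, 21% in delta and 54% in eta, since “the plateaus look like catalyst death, not equilibrium”.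

7. The flasks give 45.0% in zeta, 45.0% in delta and 65.1% in eta, so eta is highest.

    target + catalyst ⇌ isomer of the product A + catalyst, rate k1*[catalyst]*[target] forward; the back reaction follows from the equilibrium constant (K = 0.100, k = 0.0530 M⁻¹ s⁻¹, Ea = 57.0 kJ mol⁻¹, ΔH = −22.0 kJ mol⁻¹)
    starting material + catalyst ⇌ target + catalyst, rate k2*[starting material]*[catalyst] forward; the back reaction follows from the equilibrium constant (K = 3.20, k = 0.0630 M⁻¹ s⁻¹, Ea = 68.0 kJ mol⁻¹, ΔH = −65.0 kJ mol⁻¹)
    isomer of the product A + catalyst ⇌ isomer of the product B + catalyst, rate k3*[catalyst]*[isomer of the product A] forward; the back reaction follows from the equilibrium constant (K = 1.20, k = 0.0990 M⁻¹ s⁻¹, Ea = 58.0 kJ mol⁻¹, ΔH = −14.0 kJ mol⁻¹)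
    (constants at 25 °C)

8. In delta the forward step alone has a half-life of 1.7 h at 0.883 h, against the 28.0 h that zeta spends hot; zeta goes from 55.2% target at 12.0 h to 45.0% beside 49.4% starting material at 40.0 h, a ratio of 0.911 against the reckoned 0.843. A flask like delta kept at 65 °C has a reckoned ratio of 0.0898 and ends at 0.144, with 12.5% target.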